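The lower flavan-3-ol is traced back to its flavonol. In ring C of that unit, O1–C2 is read as the carbonyl group of a tri-O-benzylgalloyl chloride and C3–C4 as an α-alkoxyacetyl chain on C4a, while C8a of ring A carries fluorine ortho to a temporary C4 ketone that acidifies C3–H and activates C8a. One operation, enolate C-acylation followed by SNAr ring closure, forms C2–C3 and O1–C8a. Reduction through the flavylium ion, oxidation to the flavan-3-one and a dynamic kinetic transfer hydrogenation, an anthocyanidin-reductase mimic, set 2R,3R. C8 bromination, aryl-cerium addition to (2S)-liquiritigenin dibenzyl ether, dehydration and a cis-selective, debenzylating hydrogenation finish the target.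

Key step: step 4

Assumption: RuCl(TsDPEN)(p-cymene) is used as the catalyst enantiomer that gives the 2R,3R alcohol in step 7; one calibration run settles the choice.

Step 1
Reactants: 1 4-methoxybenzyl alcohol; 2 2-chloro-N-methoxy-N-methylacetamide
Product: 4 N-methoxy-2-[(4-methoxybenzyl)oxy]-N-methylacetamide, via sodium 4-methoxybenzyl oxide 3 (not isolated)
Conditions: NaH, THF, 0 °C; then 2, n-Bu4NI (cat.), 0 °C to rt
Reagents that add atoms: none
Why: Williamson ether synthesis: the alkoxide displaces chloride from the activated α-chloro amide by SN2, while the N-methoxy-N-methylamide carbonyl is too poor an acylating agent to be attacked at 0 °C.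

Step 2
Reactants: 5 5-fluororesorcinol
Product: 6 1,3-bis(benzyloxy)-5-fluorobenzene
Conditions: BnBr, K2CO3, DMF, rt
Reagents that add atoms: benzyl bromide, BrCc1ccccc1
Why: Williamson O-alkylation of both phenoxides with a primary benzylic bromide, for which carbonate in DMF should give O- and not C-alkylation.

Step 3
Reactants: 6 1,3-bis(benzyloxy)-5-fluorobenzene; 4 N-methoxy-2-[(4-methoxybenzyl)oxy]-N-methylacetamide
Product: 8 1-[2,4-bis(benzyloxy)-6-fluorophenyl]-2-[(4-methoxybenzyl)oxy]ethan-1-one, via aryllithium 7 (not isolated)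
Conditions: n-BuLi, THF, −78 °C; then 4, −78 to −40 °C; aq. NH4Cl
Reagents that add atoms: none
Why: Directed ortho-metalation: the proton flanked by fluorine and benzyloxy is the most acidic ring proton, the 2-fluoroaryllithium is stable against LiF loss at −78 °C, and acylation by the N-methoxy-N-methylamide stops at the ketone because the chelated tetrahedral adduct survives until work-up.

Step 4
Reactants: 8 1-[2,4-bis(benzyloxy)-6-fluorophenyl]-2-[(4-methoxybenzyl)oxy]ethan-1-one; 9 3,4,5-tris(benzyloxy)benzoyl chloride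
Product: 12 5,7-bis(benzyloxy)-3-[(4-methoxybenzyl)oxy]-2-[3,4,5-tris(benzyloxy)phenyl]-4H-chromen-4-one, via lithium Z-enolate 10 (not isolated), via lithium 1,3-diketonate 11 (not isolated)
Conditions: LiN(SiMe3)2 (2.1 equiv), toluene/THF, −78 °C; 9, −78 to 0 °C; then DMF, 80 °C
Reagents that add atoms: none
Why: The lithium enolate of 8 is C-acylated by the aroyl chloride (Claisen-type condensation, C2–C3), and the second equivalent of base converts the 2-alkoxy-1,3-diketone into its lithium diketonate. On warming, the diketonate oxygen that was the acyl chloride carbonyl oxygen attacks C8a ipso to fluorine; the ortho C4 carbonyl stabilises the anionic σ-adduct and fluoride leaves (intramolecular SNAr, O1–C8a), the two benzyloxy groups being meta to C8a and therefore not deactivating. The closest known reaction type is the one-pot acylation/SNAr synthesis of chromones and flavones from 2-fluoroaryl ketones. Ring C closes by a 6-exo-trig addition–elimination at the arene carbon, the only six-membered mode open to either enolate oxygen. No stereocentre is created: C2 and C3 are left trigonal on purpose and are set together in step 7. The step needs C- over O-acylation (lithium counter-ion in toluene; any enol ester should be returned to the diketonate by acyl transfer) and displacement of fluoride only, which the single C–F bond next to the ketone secures.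

Step 5
Reactants: 12 5,7-bis(benzyloxy)-3-[(4-methoxybenzyl)oxy]-2-[3,4,5-tris(benzyloxy)phenyl]-4H-chromen-4-one
Product: 16 5,7-bis(benzyloxy)-2-[3,4,5-tris(benzyloxy)phenyl]chroman-3-ol (racemic, 2,3-cis/trans mixture), via flav-2-en-4-ol 13 (not isolated), via flavylium trifluoroacetate 14 (not isolated), via 3-O-PMB flavan 15 (not isolated)
Conditions: LiAlH4, THF, 0 °C; aq. KNaC4H4O6 work-up; crude in CH2Cl2, Et3SiH (excess), CF3CO2H, −20 to 20 °C
Reagents that add atoms: none
Why: Hydride reduction of the chromone carbonyl (the classical entry from flavonol ethers to anthocyanidin ethers) gives an allylic enol-ether carbinol that CF3CO2H ionises to the flavylium ion, which Et3SiH reduces by ionic hydrogenation (two hydrides, one proton) to the 3-O-PMB flavan before the acid cleaves the PMB ether with the silane as cation scavenger; the racemic cis/trans mixture is tolerated because C2 and C3 are reset in steps 6 and 7, and any flavan-3-one formed by loss of the PMB cation from a protonated enol ether converges in step 6.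

Step 6
Reactants: 16 5,7-bis(benzyloxy)-2-[3,4,5-tris(benzyloxy)phenyl]chroman-3-ol (racemic mixture)
Product: 17 5,7-bis(benzyloxy)-2-[3,4,5-tris(benzyloxy)phenyl]chroman-3-one (racemic)
Conditions: DMP (1,1,1-triacetoxy-1,1-dihydro-1,2-benziodoxol-3(1H)-one), NaHCO3, wet CH2Cl2, 0 °C to rt
Reagents that add atoms: none
Why: Periodinane oxidation of a secondary alcohol, by which all stereoisomers of 16 should converge on one racemic flavan-3-one.

Step 7
Reactants: 17 5,7-bis(benzyloxy)-2-[3,4,5-tris(benzyloxy)phenyl]chroman-3-one (racemic)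
Product: 18 (2R,3R)-5,7-bis(benzyloxy)-2-[3,4,5-tris(benzyloxy)phenyl]chroman-3-ol (penta-O-benzyl-(−)-epigallocatechin)
Conditions: RuCl(TsDPEN)(p-cymene) (cat., the enantiomer that gives (2R,3R)-18), HCO2H/Et3N (2:5), degassed DMF, 30 °C
Reagents that add atoms: none
Why: Asymmetric transfer hydrogenation with dynamic kinetic resolution: C2–H (α to the ketone, benzylic and α-oxygenated) epimerises through the enol in the amine-rich medium, the chiral Ru hydride reduces the 2R ketone faster and delivers hydride to the C3 face anti to the 2-aryl group, so that C2 (R) and C3 (R, OH cis to aryl) should be set together under catalyst control.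

Step 8
Reactants: 18 (2R,3R)-5,7-bis(benzyloxy)-2-[3,4,5-tris(benzyloxy)phenyl]chroman-3-ol
Product: 19 (2R,3R)-5,7-bis(benzyloxy)-8-bromo-2-[3,4,5-tris(benzyloxy)phenyl]chroman-3-ol
Conditions: NBS, CH2Cl2, −40 °C
Reagents that add atoms: N-bromosuccinimide, O=C1CCC(=O)N1Br
Why: Electrophilic aromatic bromination of the phloroglucinol-type ring A at C8, the site ortho to O1 and to the 7-benzyloxy group that is preferred over C6 in 5,7-di-O-benzylated flavan-3-ols, while the flanked positions of ring B are less reactive.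

Step 9
Reactants: 20 (2S)-liquiritigenin ((2S)-7-hydroxy-2-(4-hydroxyphenyl)chroman-4-one)
Product: 21 (2S)-7-(benzyloxy)-2-[4-(benzyloxy)phenyl]chroman-4-one
Conditions: BnOH, PPh3, DIAD, THF, 0 °C to rt
Reagents that add atoms: benzyl alcohol, OCc1ccccc1
Why: Mitsunobu etherification benzylates both phenols without a free base, so the base-induced ring opening that racemises flavanones is avoided and the chiral-pool C2 (S) stereocentre is kept.

Step 10
Reactants: 19 (2R,3R)-5,7-bis(benzyloxy)-8-bromo-2-[3,4,5-tris(benzyloxy)phenyl]chroman-3-ol; 21 (2S)-7-(benzyloxy)-2-[4-(benzyloxy)phenyl]chroman-4-one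
Product: 25 (2R,3R)-5,7-bis(benzyloxy)-8-{(2S)-7-(benzyloxy)-2-[4-(benzyloxy)phenyl]-2H-chromen-4-yl}-2-[3,4,5-tris(benzyloxy)phenyl]chroman-3-ol, via dilithio species 22 (not isolated), via aryl-dichlorocerium species 23 (not isolated), via tertiary carbinol 24 (not isolated)
Conditions: n-BuLi (2.2 equiv), THF, −78 °C; CeCl3, −78 °C; 21, −78 to −30 °C; aq. NH4Cl; then p-TsOH·H2O (cat.), CH2Cl2, rt
Reagents that add atoms: none
Why: Deprotonation of the 3-OH and Br/Li exchange give the C8 aryllithium, transmetalation to the less basic organocerium favours 1,2-addition over enolisation of the flavanone, and acid-catalysed E1 dehydration of the doubly benzylic tertiary carbinol gives the conjugated flav-3-ene without touching C2 of either unit.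

Step 11
Reactants: 25 (2R,3R)-5,7-bis(benzyloxy)-8-{(2S)-7-(benzyloxy)-2-[4-(benzyloxy)phenyl]-2H-chromen-4-yl}-2-[3,4,5-tris(benzyloxy)phenyl]chroman-3-ol
Product: 26 (2R,3R)-8-[(2S,4S)-7-hydroxy-2-(4-hydroxyphenyl)chroman-4-yl]-2-(3,4,5-trihydroxyphenyl)chroman-3,5,7-triol (CNP0220331.2)
Conditions: H2 (1 atm), Pd(OH)2/C, THF/MeOH, rt
Reagents that add atoms: none
Why: Heterogeneous hydrogenation should add H2 to C3=C4 from the face opposite the 2-aryl group of the upper unit, which places the C4 aryl cis to it (4S), and the same catalyst hydrogenolyses the seven benzyl ethers, while the benzylic C2–O1 bonds of flavans normally survive these mild conditions.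

Compound list

1 | 4-methoxybenzyl alcohol | COc1ccc(CO)cc1 | starting material
2 | 2-chloro-N-methoxy-N-methylacetamide | CON(C)C(=O)CCl | starting material
3 | sodium 4-methoxybenzyl oxide | COc1ccc(CO[Na])cc1 | intermediate (not isolated)
4 | N-methoxy-2-[(4-methoxybenzyl)oxy]-N-methylacetamide | COc1ccc(COCC(=O)N(C)OC)cc1 | intermediate
5 | 5-fluororesorcinol (5-fluorobenzene-1,3-diol) | Oc1cc(O)cc(F)c1 | starting material
6 | 1,3-bis(benzyloxy)-5-fluorobenzene | Fc1cc(OCc2ccccc2)cc(OCc2ccccc2)c1 | intermediate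
7 | [2,4-bis(benzyloxy)-6-fluorophenyl]lithium | [Li]c1c(F)cc(OCc2ccccc2)cc1OCc1ccccc1 | intermediate (not isolated)
8 | 1-[2,4-bis(benzyloxy)-6-fluorophenyl]-2-[(4-methoxybenzyl)oxy]ethan-1-one | COc1ccc(COCC(=O)c2c(F)cc(OCc3ccccc3)cc2OCc2ccccc2)cc1 | intermediate
9 | 3,4,5-tris(benzyloxy)benzoyl chloride | O=C(Cl)c1cc(OCc2ccccc2)c(OCc2ccccc2)c(OCc2ccccc2)c1 | starting material
10 | lithium (Z)-enolate of 8 | [Li]O/C(=C\OCc1ccc(OC)cc1)c1c(F)cc(OCc2ccccc2)cc1OCc1ccccc1 | intermediate (not isolated)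
11 | lithium enolate of 1-[2,4-bis(benzyloxy)-6-fluorophenyl]-2-[(4-methoxybenzyl)oxy]-3-[3,4,5-tris(benzyloxy)phenyl]propane-1,3-dione | [Li]OC(=C(OCc1ccc(OC)cc1)C(=O)c1c(F)cc(OCc2ccccc2)cc1OCc1ccccc1)c1cc(OCc2ccccc2)c(OCc2ccccc2)c(OCc2ccccc2)c1 | intermediate (not isolated)
12 | 5,7-bis(benzyloxy)-3-[(4-methoxybenzyl)oxy]-2-[3,4,5-tris(benzyloxy)phenyl]-4H-chromen-4-one | COc1ccc(COc2c(-c3cc(OCc4ccccc4)c(OCc4ccccc4)c(OCc4ccccc4)c3)oc3cc(OCc4ccccc4)cc(OCc4ccccc4)c3c2=O)cc1 | intermediate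
13 | 5,7-bis(benzyloxy)-3-[(4-methoxybenzyl)oxy]-2-[3,4,5-tris(benzyloxy)phenyl]-4H-chromen-4-ol (racemic at C4) | COc1ccc(COC2=C(c3cc(OCc4ccccc4)c(OCc4ccccc4)c(OCc4ccccc4)c3)Oc3cc(OCc4ccccc4)cc(OCc4ccccc4)c3C2O)cc1 | intermediate (not isolated)
14 | 5,7-bis(benzyloxy)-3-[(4-methoxybenzyl)oxy]-2-[3,4,5-tris(benzyloxy)phenyl]chromenylium trifluoroacetate | COc1ccc(COc2cc3c(OCc4ccccc4)cc(OCc4ccccc4)cc3[o+]c2-c2cc(OCc3ccccc3)c(OCc3ccccc3)c(OCc3ccccc3)c2)cc1.[O-]C(=O)C(F)(F)F | intermediate (not isolated)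
15 | 5,7-bis(benzyloxy)-3-[(4-methoxybenzyl)oxy]-2-[3,4,5-tris(benzyloxy)phenyl]chromane (racemic, 2,3-cis/trans mixture, no centre defined) | COc1ccc(COC2Cc3c(OCc4ccccc4)cc(OCc4ccccc4)cc3OC2c2cc(OCc3ccccc3)c(OCc3ccccc3)c(OCc3ccccc3)c2)cc1 | intermediate (not isolated)
16 | 5,7-bis(benzyloxy)-2-[3,4,5-tris(benzyloxy)phenyl]chroman-3-ol (racemic, 2,3-cis/trans mixture, no centre defined) | OC1Cc2c(OCc3ccccc3)cc(OCc3ccccc3)cc2OC1c1cc(OCc2ccccc2)c(OCc2ccccc2)c(OCc2ccccc2)c1 | intermediate
17 | 5,7-bis(benzyloxy)-2-[3,4,5-tris(benzyloxy)phenyl]chroman-3-one (racemic, C2 labile) | O=C1Cc2c(OCc3ccccc3)cc(OCc3ccccc3)cc2OC1c1cc(OCc2ccccc2)c(OCc2ccccc2)c(OCc2ccccc2)c1 | intermediate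
18 | (2R,3R)-5,7-bis(benzyloxy)-2-[3,4,5-tris(benzyloxy)phenyl]chroman-3-ol | O[C@@H]1Cc2c(OCc3ccccc3)cc(OCc3ccccc3)cc2O[C@@H]1c1cc(OCc2ccccc2)c(OCc2ccccc2)c(OCc2ccccc2)c1 | intermediate
19 | (2R,3R)-5,7-bis(benzyloxy)-8-bromo-2-[3,4,5-tris(benzyloxy)phenyl]chroman-3-ol | O[C@@H]1Cc2c(OCc3ccccc3)cc(OCc3ccccc3)c(Br)c2O[C@@H]1c1cc(OCc2ccccc2)c(OCc2ccccc2)c(OCc2ccccc2)c1 | intermediate
20 | (2S)-liquiritigenin | Oc1ccc([C@@H]2CC(=O)c3ccc(O)cc3O2)cc1 | starting material
21 | (2S)-7-(benzyloxy)-2-[4-(benzyloxy)phenyl]chroman-4-one | c1ccccc1COc1ccc([C@@H]2CC(=O)c3ccc(OCc4ccccc4)cc3O2)cc1 | intermediate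
22 | dilithio species of 19 (C8–Li, 3-OLi) | [Li]O[C@@H]1Cc2c(OCc3ccccc3)cc(OCc3ccccc3)c([Li])c2O[C@@H]1c1cc(OCc2ccccc2)c(OCc2ccccc2)c(OCc2ccccc2)c1 | intermediate (not isolated)
23 | C8 aryl-dichlorocerium species (3-OLi) | [Li]O[C@@H]1Cc2c(OCc3ccccc3)cc(OCc3ccccc3)c([Ce](Cl)Cl)c2O[C@@H]1c1cc(OCc2ccccc2)c(OCc2ccccc2)c(OCc2ccccc2)c1 | intermediate (not isolated)
24 | (2R,3R)-5,7-bis(benzyloxy)-8-{(2S)-7-(benzyloxy)-2-[4-(benzyloxy)phenyl]-4-hydroxychroman-4-yl}-2-[3,4,5-tris(benzyloxy)phenyl]chroman-3-ol (C4 carbinol centre undefined) | c1ccccc1COc1ccc([C@@H]2CC(O)(c3c(OCc5ccccc5)cc(OCc5ccccc5)c4c3O[C@H](c3cc(OCc5ccccc5)c(OCc5ccccc5)c(OCc5ccccc5)c3)[C@H](O)C4)c3ccc(OCc5ccccc5)cc3O2)cc1 | intermediate (not isolated)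
25 | (2R,3R)-5,7-bis(benzyloxy)-8-{(2S)-7-(benzyloxy)-2-[4-(benzyloxy)phenyl]-2H-chromen-4-yl}-2-[3,4,5-tris(benzyloxy)phenyl]chroman-3-ol | c1ccccc1COc1ccc([C@@H]2C=C(c3c(OCc5ccccc5)cc(OCc5ccccc5)c4c3O[C@H](c3cc(OCc5ccccc5)c(OCc5ccccc5)c(OCc5ccccc5)c3)[C@H](O)C4)c3ccc(OCc5ccccc5)cc3O2)cc1 | intermediate
26 | (2R,3R)-8-[(2S,4S)-7-hydroxy-2-(4-hydroxyphenyl)chroman-4-yl]-2-(3,4,5-trihydroxyphenyl)chroman-3,5,7-triol | Oc1ccc([C@@H]2C[C@H](c3c(O)cc(O)c4c3O[C@H](c3cc(O)c(O)c(O)c3)[C@H](O)C4)c3ccc(O)cc3O2)cc1 | target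

Total step count: 11. Longest linear sequence: 9 steps (steps 2, 3, 4, 5, 6, 7, 8, 10, 11).

Steps most likely to fail

First, step 4. The hindered enolate may be acylated on oxygen instead of carbon, or the crowded diketonate may suffer retro-Claisen cleavage before the ring closes. The fallback sets out from 8 and comes back at 12. The lithium enolate of 8 (LiN(i-Pr)2, THF, −78 °C) is added to 3,4,5-tris(benzyloxy)benzaldehyde and quenched cold, which should give 1-[2,4-bis(benzyloxy)-6-fluorophenyl]-3-hydroxy-2-[(4-methoxybenzyl)oxy]-3-[3,4,5-tris(benzyloxy)phenyl]propan-1-one F1. Periodinane oxidation of the carbinol should give the 2-alkoxy-1,3-diketone F2, so that the C2–C3 bond comes from an aldol addition and not from an acylation. Cs2CO3 in DMF at 60 °C should then close ring C by SNAr to 12.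

Second, step 7. Epimerisation at C2 may be too slow relative to hydride transfer, so that the reduction behaves as a plain kinetic resolution, or the catalyst may discriminate the ketone faces poorly. The fallback sets out from 17 and comes back at 18. LiBH(s-Bu)3 in THF at −78 °C should reduce 17 anti to the 2-aryl group to the racemic 2,3-cis alcohol F3. Esterification with (S)-2-methoxy-2-phenylacetic acid (DCC, DMAP) should give the diastereomeric esters of the 2R,3R alcohol F4 and of the 2S,3S alcohol F5, which are separated by chromatography. LiOH in THF/H2O releases 18 from F4; F5 can be hydrolysed and reoxidised to 17 for recycling.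

Third, step 10. The hindered, doubly ortho-substituted aryl-metal may deprotonate the flavanone at C3 instead of adding to the carbonyl group. The fallback sets out from 21 and 19 and comes back at 25. Enolisation of 21 is used productively: KN(SiMe3)2 and N-phenylbis(trifluoromethanesulfonimide) in THF at −78 °C should give (2S)-7-(benzyloxy)-2-[4-(benzyloxy)phenyl]-2H-chromen-4-yl trifluoromethanesulfonate F6. Br/Li exchange on 19 as in step 10 and a quench with 2-isopropoxy-4,4,5,5-tetramethyl-1,3,2-dioxaborolane should give the C8 pinacol boronate F7. Suzuki–Miyaura coupling of F6 and F7 (Pd(OAc)2, SPhos, K3PO4, toluene/H2O, 60 °C) should give 25 directly.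

Further compounds

F1 | step 4 | 1-[2,4-bis(benzyloxy)-6-fluorophenyl]-3-hydroxy-2-[(4-methoxybenzyl)oxy]-3-[3,4,5-tris(benzyloxy)phenyl]propan-1-one (racemic syn/anti mixture) | OC(c1cc(OCc2ccccc2)c(OCc2ccccc2)c(OCc2ccccc2)c1)C(OCc1ccc(OC)cc1)C(=O)c1c(F)cc(OCc2ccccc2)cc1OCc1ccccc1
F2 | step 4 | 1-[2,4-bis(benzyloxy)-6-fluorophenyl]-2-[(4-methoxybenzyl)oxy]-3-[3,4,5-tris(benzyloxy)phenyl]propane-1,3-dione | O=C(c1cc(OCc2ccccc2)c(OCc2ccccc2)c(OCc2ccccc2)c1)C(OCc1ccc(OC)cc1)C(=O)c1c(F)cc(OCc2ccccc2)cc1OCc1ccccc1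
F3 | step 7 | racemic 2,3-cis-5,7-bis(benzyloxy)-2-[3,4,5-tris(benzyloxy)phenyl]chroman-3-ol (both enantiomers) | O[C@@H]1Cc2c(OCc3ccccc3)cc(OCc3ccccc3)cc2O[C@@H]1c1cc(OCc2ccccc2)c(OCc2ccccc2)c(OCc2ccccc2)c1.O[C@H]1Cc2c(OCc3ccccc3)cc(OCc3ccccc3)cc2O[C@H]1c1cc(OCc2ccccc2)c(OCc2ccccc2)c(OCc2ccccc2)c1
F4 | step 7 | (2R,3R)-5,7-bis(benzyloxy)-2-[3,4,5-tris(benzyloxy)phenyl]chroman-3-yl (S)-2-methoxy-2-phenylacetate | O=C(O[C@@H]1Cc2c(OCc3ccccc3)cc(OCc3ccccc3)cc2O[C@@H]1c1cc(OCc2ccccc2)c(OCc2ccccc2)c(OCc2ccccc2)c1)[C@@H](OC)c1ccccc1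
F5 | step 7 | (2S,3S)-5,7-bis(benzyloxy)-2-[3,4,5-tris(benzyloxy)phenyl]chroman-3-yl (S)-2-methoxy-2-phenylacetate | O=C(O[C@H]1Cc2c(OCc3ccccc3)cc(OCc3ccccc3)cc2O[C@H]1c1cc(OCc2ccccc2)c(OCc2ccccc2)c(OCc2ccccc2)c1)[C@@H](OC)c1ccccc1
F6 | step 10 | (2S)-7-(benzyloxy)-2-[4-(benzyloxy)phenyl]-2H-chromen-4-yl trifluoromethanesulfonate | c1ccccc1COc1ccc([C@@H]2C=C(OS(=O)(=O)C(F)(F)F)c3ccc(OCc4ccccc4)cc3O2)cc1
F7 | step 10 | (2R,3R)-5,7-bis(benzyloxy)-8-(4,4,5,5-tetramethyl-1,3,2-dioxaborolan-2-yl)-2-[3,4,5-tris(benzyloxy)phenyl]chroman-3-ol | CC1(C)OB(c2c(OCc3ccccc3)cc(OCc3ccccc3)c3c2O[C@H](c2cc(OCc4ccccc4)c(OCc4ccccc4)c(OCc4ccccc4)c2)[C@H](O)C3)OC1(C)C
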